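**Strategy.** The cyclohexenone ring is numbered C1 (C=O), C2=C3, C4, C5 (secondary carbinols), C6 (tertiary carbinol). It is cut at C2=C3 and at C1–C6. C3–C6 are the four carbons of L-tartaric acid: its two stereocentres become the trans-diol C4/C5 and steer a chelate-controlled Grignard addition that sets C6. Ethyl vinyl ether supplies C1–C2 and serves twice as nucleophile, lithiated at C1 and later as enol ether at C2. The key step exploits the γ-oxygenated enone C1(=O)–C2=C3–C4(O): an acyclic aldehyde/enol ether closes C2–C3 by a silyl-triflate Mukaiyama cyclisation, and acid work-up collapses the adduct to the enone, leaving the remote Z-alkene untouched.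

Key step: step 7

Remark: the SMILES is read as (4S,5R,6R), so C5–OH and C6–OH are cis and C4–OH is trans to both. The chain is (12Z)-henicos-12-en-1-yl. The (2R,3R) centres of L-tartrate map onto C4 and C5 with no change of geometry.

Step 1
Reactants: 1 12-bromododecan-1-ol
Product: 2 12-bromododecanal
Conditions: TEMPO (cat.), PhI(OAc)2, CH2Cl2, rt
Reagents that add atoms: none
Why: The oxoammonium (TEMPO/PhI(OAc)2) alcohol oxidation stops at the aldehyde and does not disturb the primary bromide.

Step 2
Reactants: 2 12-bromododecanal; 3 nonyltriphenylphosphonium bromide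
Product: 5 (Z)-1-bromohenicos-12-ene, via nonylidenetriphenylphosphorane 4 (not isolated)
Conditions: 3, NaHMDS, THF, 0 °C; then 2, −78 °C → rt
Reagents that add atoms: none
Why: The Wittig olefination of a non-stabilised ylide under lithium-free conditions passes through the kinetically favoured cis-oxaphosphetane and should set the Z-alkene, while the cold ylide is too slow to alkylate the primary bromide.

Step 3
Reactants: 6 dimethyl (4R,5R)-2,2-dimethyl-1,3-dioxolane-4,5-dicarboxylate (dimethyl 2,3-O-isopropylidene-L-tartrate)
Product: 7 (4R,5R)-N4,N5-dimethoxy-N4,N5,2,2-tetramethyl-1,3-dioxolane-4,5-dicarboxamide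
Conditions: MeNH(OMe)·HCl, i-PrMgCl, THF, −20 → 0 °C
Reagents that add atoms: N,O-dimethylhydroxylamine hydrochloride, CNOC.Cl
Why: Weinreb amide synthesis by aminolysis of both esters with the chloromagnesium amide leaves untouched the two purchased stereocentres (future C4 and C5), which sit in the thermodynamically preferred trans-dioxolane.

Step 4
Reactants: 7 bis-Weinreb amide; 8 ethyl vinyl ether
Product: 10 (4R,5R)-5-(2-ethoxyacryloyl)-N-methoxy-N,2,2-trimethyl-1,3-dioxolane-4-carboxamide, via 1-ethoxyvinyllithium 9 (not isolated)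
Conditions: 8, t-BuLi, THF, −78 → 0 °C; then slow addition to 7 (slight excess), THF, −78 °C; pH 7 buffer
Reagents that add atoms: none
Why: In this Weinreb ketone synthesis with an acetyl-anion equivalent (forming C1–C6), the C2 symmetry of 7 makes both amides equivalent, the chelated tetrahedral adduct survives until the quench so no over-addition occurs at that carbon, and its negative charge should slow attack on the second amide.

Step 5
Reactants: 5 (Z)-1-bromohenicos-12-ene; 10 keto amide
Product: 12 (4R,5R)-5-[(3R,15Z)-2-ethoxy-3-hydroxytetracosa-1,15-dien-3-yl]-N-methoxy-N,2,2-trimethyl-1,3-dioxolane-4-carboxamide, via (Z)-henicos-12-enylmagnesium bromide 11 (not isolated)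
Conditions: 5, Mg, Et2O, reflux; then 10, MgBr2·OEt2, CH2Cl2/Et2O, −78 → −40 °C; pH 7 buffer
Reagents that add atoms: none
Why: In this Cram-chelate-controlled Grignard 1,2-addition, magnesium bridges the ketone oxygen and the dioxolane oxygen on C5 and the chain enters from the C5–H face (anti to C4), which sets C6 as R with its oxygen cis to the C5 oxygen, while the ketone reacts far faster than the Weinreb amide at this temperature.

Step 6
Reactants: 12 tertiary alcohol
Product: 13 (4R,5R)-5-[(3R,15Z)-2-ethoxy-3-hydroxytetracosa-1,15-dien-3-yl]-2,2-dimethyl-1,3-dioxolane-4-carbaldehyde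
Conditions: DIBAL-H (2.5 equiv), THF, −78 °C; aq. Rochelle salt
Reagents that add atoms: none
Why: In the Weinreb amide reduction the chelated aluminium hemiaminal collapses to the C3 aldehyde only on the non-acidic work-up, so over-reduction, enol-ether hydrolysis and C4 epimerisation are avoided, and a lactol to the C6 hydroxyl would be a strained trans-fused bicycle.

Step 7
Reactants: 13 hydroxy aldehyde enol ether
Product: 16 (4S,5R,6R)-6-hydroxy-6-[(12Z)-henicos-12-en-1-yl]-4,5-(isopropylidenedioxy)cyclohex-2-en-1-one, via tertiary TMS ether 14 (not isolated), via 1-ethoxy-3-silyloxycyclohexene 15 (not isolated)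
Conditions: TMSOTf (2.3 equiv), 2,6-di-tert-butyl-4-methylpyridine (DTBMP, 3 equiv), CH2Cl2, −78 → −40 °C; then 0.5 M aq. HCl, THF, 0 °C → rt
Reagents that add atoms: water, O
Why: TMSOTf first caps the C6 hydroxyl (14) and then activates the aldehyde, the terminal enol-ether carbon C2 attacks C3, and the hindered pyridine removes the only α-proton of the resulting O-ethyl oxocarbenium ion at C1 (C2–H, since C6 is quaternary) to give 15. The closest known reaction types are the Mukaiyama aldol addition of alkyl enol ethers to Lewis-acid-activated aldehydes (also the C–C bond-forming half of the Ferrier carbocyclisation) and, for the work-up, the acid collapse of a 3-alkoxyallylic alcohol derivative in the Stork–Danheiser enone synthesis. The one ring that closes, C1–C6, does so in the 6-(enolendo)-exo-trig mode through the new C2–C3 bond. The only new stereocentre, C3, needs no control because aqueous acid ionises its allylic silyloxy group, water adds at C1 and ethanol leaves, which turns C2–C3 into the enone double bond, while C4, C5 and C6 are spectators. The step needs C–C bond formation to outrun enolisation of the α-alkoxy aldehyde (C4) and protonolysis of the enol ether, which low temperature, a proton-specific non-nucleophilic base, the absence of any enolate-forming base and the intramolecular setting should secure; the trans-dioxolane also keeps the C6 oxygen from masking C3 as a lactol. The isolated Z-alkene of the chain is far less nucleophilic than the 1,1-disubstituted enol ether, and no metathesis, osmium, peracid or hydrogenation reagent is ever present.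

Step 8
Reactants: 16 enone acetonide
Product: 17 (4S,5R,6R)-4,5,6-trihydroxy-6-[(12Z)-henicos-12-en-1-yl]cyclohex-2-en-1-one (target)
Conditions: TFA/H2O (9:1), CH2Cl2, 0 °C → rt
Reagents that add atoms: none
Why: Acid-catalysed acetal hydrolysis cleaves only the C–O bonds at the ketal carbon, is helped by the strain of the trans-fused dioxolane, and touches no stereocentre or alkene.

Compound list
1 | 12-bromododecan-1-ol | OCCCCCCCCCCCCBr | starting material
2 | 12-bromododecanal | O=CCCCCCCCCCCCBr | intermediate
3 | nonyltriphenylphosphonium bromide | CCCCCCCCC[P+](c1ccccc1)(c1ccccc1)c1ccccc1.[Br-] | starting material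
4 | nonylidenetriphenylphosphorane | CCCCCCCCC=P(c1ccccc1)(c1ccccc1)c1ccccc1 | intermediate
5 | (Z)-1-bromohenicos-12-ene | CCCCCCCC/C=C\CCCCCCCCCCCBr | intermediate
6 | dimethyl (4R,5R)-2,2-dimethyl-1,3-dioxolane-4,5-dicarboxylate | COC(=O)[C@@H]1OC(C)(C)O[C@H]1C(=O)OC | starting material
7 | (4R,5R)-N4,N5-dimethoxy-N4,N5,2,2-tetramethyl-1,3-dioxolane-4,5-dicarboxamide | CON(C)C(=O)[C@@H]1OC(C)(C)O[C@H]1C(=O)N(C)OC | intermediate
8 | ethyl vinyl ether | C=COCC | starting material
9 | 1-ethoxyvinyllithium | [Li]C(=C)OCC | intermediate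
10 | (4R,5R)-5-(2-ethoxyacryloyl)-N-methoxy-N,2,2-trimethyl-1,3-dioxolane-4-carboxamide | C=C(OCC)C(=O)[C@@H]1OC(C)(C)O[C@H]1C(=O)N(C)OC | intermediate
11 | (Z)-henicos-12-enylmagnesium bromide | CCCCCCCC/C=C\CCCCCCCCCCC[Mg]Br | intermediate
12 | (4R,5R)-5-[(3R,15Z)-2-ethoxy-3-hydroxytetracosa-1,15-dien-3-yl]-N-methoxy-N,2,2-trimethyl-1,3-dioxolane-4-carboxamide | CCCCCCCC/C=C\CCCCCCCCCCC[C@](O)(C(=C)OCC)[C@@H]1OC(C)(C)O[C@H]1C(=O)N(C)OC | intermediate
13 | (4R,5R)-5-[(3R,15Z)-2-ethoxy-3-hydroxytetracosa-1,15-dien-3-yl]-2,2-dimethyl-1,3-dioxolane-4-carbaldehyde | CCCCCCCC/C=C\CCCCCCCCCCC[C@](O)(C(=C)OCC)[C@@H]1OC(C)(C)O[C@H]1C=O | intermediate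
14 | trimethylsilyl ether of 13 at the tertiary (C6) oxygen | CCCCCCCC/C=C\CCCCCCCCCCC[C@](O[Si](C)(C)C)(C(=C)OCC)[C@@H]1OC(C)(C)O[C@H]1C=O | intermediate
15 | 1-ethoxy-6-[(12Z)-henicos-12-en-1-yl]-4,5-(isopropylidenedioxy)-3,6-bis(trimethylsilyloxy)cyclohex-1-ene, C4–C6 configured as in 16, C3 uncontrolled | CCCCCCCC/C=C\CCCCCCCCCCC[C@]1(O[Si](C)(C)C)C(OCC)=CC(O[Si](C)(C)C)[C@@H]2OC(C)(C)O[C@@H]12 | intermediate
16 | (4S,5R,6R)-6-hydroxy-6-[(12Z)-henicos-12-en-1-yl]-4,5-(isopropylidenedioxy)cyclohex-2-en-1-one | CCCCCCCC/C=C\CCCCCCCCCCC[C@]1(O)C(=O)C=C[C@@H]2OC(C)(C)O[C@@H]12 | intermediate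
17 | (4S,5R,6R)-4,5,6-trihydroxy-6-[(12Z)-henicos-12-en-1-yl]cyclohex-2-en-1-one | CCCCCCCC/C=C\CCCCCCCCCCC[C@]1(O)C(=O)C=C[C@H](O)[C@H]1O | target

Total step count: 8.
Longest linear sequence: 6 steps (3, 4, 5, 6, 7, 8 from 6). The chain branch (1, 2) joins at step 5 and is equally long.

Steps most likely to fail

Step 7. The enol ether may be lost by protonolysis before the C2–C3 bond forms. The activated aldehyde may enolise, with loss of configuration at C4. The trans-dioxolane may also resist the closure. The fallback sets out from 13 and comes back at 16, and it replaces the cationic closure by a stepwise enolate route. Oxalic acid on wet silica hydrolyses the enol ether to the methyl ketone aldehyde F1. Catalytic DBU in toluene closes the ring by an intramolecular aldol addition (the type of closure known for aldohexos-5-uloses) to the β-hydroxy ketone F2. MsCl/Et3N converts this into the C3 mesylate F3, which loses methanesulfonate by E1cB in the same flask to give 16.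

Step 5. Facial selectivity may erode through competing chelation by the enol-ether oxygen or through non-chelated attack, and conjugate addition to the alkoxy enone may intervene. The fallback sets out from 7 and comes back at 12, and it reverses the order of the two C–C bond formations. Grignard reagent 11 is added once to 7 to give the docos-13-enoyl ketone F4. Reagent 9 is then added in THF at −78 °C with the non-chelating lithium counter-ion. The incoming group is now C1, so polar Felkin–Anh attack (anti to the C5–O bond) leads to the same C6 configuration that chelate control gives in the main route.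

Step 4. Discrimination between the first and the second amide may be poor, which would lead to double addition next to unreacted 7. The fallback sets out from 6 and comes back at 13, and it differentiates the two termini chemically. Mono-saponification (KOH, 1 equiv, MeOH) gives the half-ester F5. 1-Chloro-N,N,2-trimethylpropenylamine converts it under neutral conditions into the acid chloride F6. Stille acylation with tributyl(1-ethoxyvinyl)stannane (Pd cat.) gives the keto ester F7. Grignard reagent 11 adds under the same chelate control to give the hydroxy ester F8. DIBAL-H at −78 °C then reduces the ester to 13.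

Further compounds
F1 | step 7 | (4R,5R)-5-[(3R,15Z)-3-hydroxy-2-oxotetracos-15-en-3-yl]-2,2-dimethyl-1,3-dioxolane-4-carbaldehyde | CCCCCCCC/C=C\CCCCCCCCCCC[C@](O)(C(C)=O)[C@@H]1OC(C)(C)O[C@H]1C=O
F2 | step 7 | 3,6-dihydroxy-6-[(12Z)-henicos-12-en-1-yl]-4,5-(isopropylidenedioxy)cyclohexan-1-one, C4–C6 as in 16, C3 uncontrolled | CCCCCCCC/C=C\CCCCCCCCCCC[C@]1(O)C(=O)CC(O)[C@@H]2OC(C)(C)O[C@@H]12
F3 | step 7 | C3 methanesulfonate of F2 | CCCCCCCC/C=C\CCCCCCCCCCC[C@]1(O)C(=O)CC(OS(C)(=O)=O)[C@@H]2OC(C)(C)O[C@@H]12
F4 | step 5 | (4R,5R)-5-[(13Z)-docos-13-enoyl]-N-methoxy-N,2,2-trimethyl-1,3-dioxolane-4-carboxamide | CCCCCCCC/C=C\CCCCCCCCCCCC(=O)[C@@H]1OC(C)(C)O[C@H]1C(=O)N(C)OC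
F5 | step 4 | (4R,5R)-5-(methoxycarbonyl)-2,2-dimethyl-1,3-dioxolane-4-carboxylic acid | COC(=O)[C@@H]1OC(C)(C)O[C@H]1C(=O)O
F6 | step 4 | methyl (4R,5R)-5-(chlorocarbonyl)-2,2-dimethyl-1,3-dioxolane-4-carboxylate | COC(=O)[C@@H]1OC(C)(C)O[C@H]1C(=O)Cl
F7 | step 4 | methyl (4R,5R)-5-(2-ethoxyacryloyl)-2,2-dimethyl-1,3-dioxolane-4-carboxylate | C=C(OCC)C(=O)[C@@H]1OC(C)(C)O[C@H]1C(=O)OC
F8 | step 4 | methyl (4R,5R)-5-[(3R,15Z)-2-ethoxy-3-hydroxytetracosa-1,15-dien-3-yl]-2,2-dimethyl-1,3-dioxolane-4-carboxylate | CCCCCCCC/C=C\CCCCCCCCCCC[C@](O)(C(=C)OCC)[C@@H]1OC(C)(C)O[C@H]1C(=O)OC
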